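## Retrosynthetic overview

1. The target comes from a bridged δ-lactone tricycle by lactone reduction, double angeloylation, oxidative unmasking of C4 and acetylation of C11. The C9–O–C15(=O) lactone masks both angelate oxygens and a C4 silyl ether masks the enone carbonyl.
2. The seven-membered ring (formed last) is closed at C1–C2 by a transannular lactone-enolate aldol onto a cyclobutanone, followed by radical removal of the C2 oxygen.
3. The cyclobutane and the six-membered ring are formed together by a crossed intramolecular [2+2] of a vinylketene with the (E)-C3=C8 alkene. The C4 carbinol centre, later oxidised away, fixes the cage configuration.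
4. The acyclic precursor comes from two catalyst-controlled vinylogous Mukaiyama aldols on a C5 enal-acetal, with 1,3-anti reduction and lactonisation in between (the δ-lactone is the first, temporary ring).

## Conventions and assumptions

- Atom labels (mine, not IUPAC), read off the target: C1 = quaternary C bearing C14H3 and C15H2O; C2 = cyclobutane CH next to C1; C3 = bridgehead CH next to the ketone; C4 = C=O; C5 = vinylic CH; C6 = vinylic C bearing C12H3; C7 = second bridgehead CH; C8 = quaternary cyclobutane C bearing C13H3; C9 = CH–OAng; C10 = CH2; C11 = CH–OAc. In these labels the target is (1S,2S,3R,7R,8R,9R,11R).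
- Assumption: 1, 4, 11, 25 and both chiral catalysts are bought (4 is otherwise two steps from prenal by acetalisation and SeO2 oxidation).
- Assumption: the ester/lactone α-carbon (label C1) is carried as an inconsequential epimer mixture until step 10 fixes it.

## Route

Step 1
Reactants: 1 methyl 2-methyl-3-oxobutanoate
Product: 3 1-methoxy-2-methyl-1,3-bis(trimethylsilyloxy)buta-1,3-diene (E/Z mixture), via silyl enol ether 2 (not isolated)
Conditions: LDA (1.05 equiv), THF, −78 °C; TMSCl; then LDA (1.1 equiv), −78 °C; TMSCl, −78 °C → rt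
Reagents that add atoms: chlorotrimethylsilane, C[Si](C)(C)Cl
Why: Two successive enolisation/O-silylation events (Chan-type bis-silyl dienol ether synthesis) remove first the doubly activated α-proton and then a γ-methyl proton; no stereocentre is formed.

Step 2
Reactants: 3 1-methoxy-2-methyl-1,3-bis(trimethylsilyloxy)buta-1,3-diene; 4 (2E)-4,4-dimethoxy-2-methylbut-2-enal
Product: 6 methyl (5R,6E)-5-hydroxy-8,8-dimethoxy-2,6-dimethyl-3-oxooct-6-enoate (C2 epimers), via bis-TMS adduct 5 (not isolated)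
Conditions: Ti(OiPr)4 (10 mol%), (R)-BINOL (10 mol%), 4 Å MS, THF, −78 → −20 °C; then PPTS, MeOH, 0 °C
Reagents that add atoms: none
Why: Catalytic asymmetric vinylogous Mukaiyama aldol in which the diene terminus adds 1,2 to the Re face of the Ti–BINOL-bound enal (ligand antipode chosen to give 5R), followed by buffered methanolysis of both TMS groups that leaves the dimethyl acetal intact.

Step 3
Reactants: 6 methyl (5R,6E)-5-hydroxy-8,8-dimethoxy-2,6-dimethyl-3-oxooct-6-enoate
Product: 7 methyl (3R,5R,6E)-3,5-dihydroxy-8,8-dimethoxy-2,6-dimethyloct-6-enoate (C2 epimers)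
Conditions: Me4NBH(OAc)3, MeCN–AcOH (1:1), −30 °C
Reagents that add atoms: none
Why: Evans–Saksena reduction, in which the C5 hydroxyl binds boron and delivers hydride intramolecularly through a chair transition state to give the 1,3-anti diol (3R).

Step 4
Reactants: 7 methyl (3R,5R,6E)-3,5-dihydroxy-8,8-dimethoxy-2,6-dimethyloct-6-enoate
Product: 9 (2E)-3-[(2R,4R)-4-hydroxy-5-methyl-6-oxooxan-2-yl]but-2-enal (C5 epimers), via lactone acetal 8 (not isolated)
Conditions: CSA (10 mol%), CH2Cl2, rt; then H2O–THF, rt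
Reagents that add atoms: water, O
Why: Acid-catalysed lactonisation of the δ-hydroxy ester (the anti diol gives the cis-4,6-disubstituted δ-lactone) followed by acetal hydrolysis in the same flask, the C9 oxygen being acylated before the enal is released so that no γ-hydroxy-enal side reactions occur and no stereocentre is touched.

Step 5
Reactants: 9 (2E)-3-[(2R,4R)-4-hydroxy-5-methyl-6-oxooxan-2-yl]but-2-enal
Product: 10 (2E)-3-[(2R,4R)-4-(tert-butyldimethylsilyloxy)-5-methyl-6-oxooxan-2-yl]but-2-enal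
Conditions: TBSCl, imidazole, DMF, rt
Reagents that add atoms: tert-butyldimethylsilyl chloride, CC(C)(C)[Si](C)(C)Cl
Why: Standard silylation of the secondary alcohol gives a robust ether at C11 that survives every step up to step 15 and is orthogonal to the later C4 triethylsilyl ether.

Step 6
Reactants: 11 tert-butyl 3-methylbut-2-enoate
Product: 12 tert-butyl[(1-tert-butoxy-3-methylbuta-1,3-dien-1-yl)oxy]dimethylsilane
Conditions: LDA, THF, −78 °C; TBSCl, DMPU, −78 °C → rt
Reagents that add atoms: tert-butyldimethylsilyl chloride, CC(C)(C)[Si](C)(C)Cl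
Why: Kinetic γ-deprotonation of the senecioate and O-silylation of the dienolate gives the silyl dienol ether; no stereocentre is formed.

Step 7
Reactants: 10 (2E)-3-[(2R,4R)-4-(tert-butyldimethylsilyloxy)-5-methyl-6-oxooxan-2-yl]but-2-enal; 12 tert-butyl[(1-tert-butoxy-3-methylbuta-1,3-dien-1-yl)oxy]dimethylsilane
Product: 14 tert-butyl (2E,5S,6E)-5-hydroxy-3-methyl-7-[(2R,4R)-4-(tert-butyldimethylsilyloxy)-5-methyl-6-oxooxan-2-yl]octa-2,6-dienoate, via trichlorosilyl ether 13 (not isolated)
Conditions: SiCl4 (1.1 equiv), (S,S)-Denmark bisphosphoramide (5 mol%), iPr2NEt (10 mol%), CH2Cl2, −78 °C; aq. NaHCO3 work-up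
Reagents that add atoms: none
Why: Lewis-base-catalysed vinylogous Mukaiyama aldol (SiCl4/chiral phosphoramide) with exclusive γ-attack on the Si face of the enal to give the 5S carbinol and the (2E)-enoate under reagent control (either C5 configuration is available by choice of catalyst antipode, which matters because this centre only steers step 9 and is erased in step 14).

Step 8
Reactants: 14 tert-butyl (2E,5S,6E)-5-hydroxy-3-methyl-7-[(2R,4R)-4-(tert-butyldimethylsilyloxy)-5-methyl-6-oxooxan-2-yl]octa-2,6-dienoate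
Product: 16 (2E,5S,6E)-3-methyl-5-(triethylsilyloxy)-7-[(2R,4R)-4-(tert-butyldimethylsilyloxy)-5-methyl-6-oxooxan-2-yl]octa-2,6-dienoic acid, via bis-TES compound 15 (not isolated)
Conditions: TESOTf (4 equiv), 2,6-lutidine (6 equiv), CH2Cl2, −78 → 23 °C; then THF–pH 7 buffer
Reagents that add atoms: triethylsilyl trifluoromethanesulfonate, CC[Si](CC)(CC)OS(=O)(=O)C(F)(F)F
Why: Silyl triflate/2,6-lutidine silylates the C5 hydroxyl and, in excess, converts the tert-butyl ester into the silyl ester with loss of isobutene, the silyl ester alone being hydrolysed on buffered work-up.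

Step 9
Reactants: 16 (2E,5S,6E)-3-methyl-5-(triethylsilyloxy)-7-[(2R,4R)-4-(tert-butyldimethylsilyloxy)-5-methyl-6-oxooxan-2-yl]octa-2,6-dienoic acid
Product: 19 bicyclo[3.1.1]heptan-6-one lactone (C2 ketone; C4–OSiEt3 on the C2 side; C6=CH2; C8–CH3 syn and C8–lactone anti to the C4–C6 bridge), via acid chloride 17 (not isolated), via vinylketene 18 (not isolated)
Conditions: 1-chloro-N,N,2-trimethylprop-1-en-1-amine, CH2Cl2, 0 °C; then syringe-pump addition to Et3N (5 equiv), PhMe (0.005 M), 110 °C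
Reagents that add atoms: none
Why: Dehydrochlorination through the cis γ-methyl group gives a vinylketene that undergoes a crossed intramolecular ketene–alkene [2+2] cycloaddition (carbonyl carbon to the CH terminus C3, α-carbon to the methyl-bearing C8), forming the cyclobutanone and the six-membered ring at once; the (E)-alkene geometry is transferred suprafacially (C13 syn, C9 anti to the new bridge) and the C4 silyloxy centre fixes the face because C4–H rather than OSiEt3 must sit next to the C8 methyl (A(1,3)/syn-pentane strain), which sets C3, C7 and C8.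

Step 10
Reactants: 19 bicyclo[3.1.1]heptan-6-one lactone
Product: 22 bridged lactone S-methyl xanthate (C1–C2 bond closed; C2–OC(=S)SCH3), via lithium aldolate 20 (not isolated), via lithium xanthate 21 (not isolated)
Conditions: LiHMDS (1.2 equiv), THF, −78 → −40 °C; CS2 (10 equiv), −40 °C; MeI (10 equiv), −40 → 0 °C
Reagents that add atoms: carbon disulfide, S=C=S; iodomethane, CI
Why: Intramolecular aldol addition of the lactone enolate (the only enolisable site, since the cyclobutanone is flanked by bridgeheads) to the strained cyclobutanone closes the seven-membered ring from the only face the tether allows, the lactone forcing C15 cis to the C9 oxygen and so fixing quaternary C1, and the tertiary alkoxide is trapped in situ as the xanthate before retro-aldol can intervene.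

Step 11
Reactants: 22 bridged lactone S-methyl xanthate
Product: 23 bridged lactone with C2–H (C4–OSiEt3; C11–OTBS; C6=CH2)
Conditions: Bu3SnH (3 equiv), AIBN (0.2 equiv), PhMe, 100 °C
Reagents that add atoms: none
Why: Barton–McCombie deoxygenation, in which the tertiary cyclobutyl radical at C2 takes hydrogen on its only open face because C1 is locked in the ring, so C2 has the target configuration, while Chugaev elimination is impossible (bridgehead β-hydrogens and quaternary C1).

Step 12
Reactants: 23 bridged lactone with C2–H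
Product: 24 9,15-diol (C9–OH; C15H2–OH; C4–OSiEt3; C11–OTBS; C6=CH2)
Conditions: LiAlH4, THF, 0 °C → rt
Reagents that add atoms: none
Why: Hydride reduction of the δ-lactone to the primary/secondary diol releases exactly the two hydroxyls that carry angelates in the target, with silyl ethers and all stereocentres untouched.

Step 13
Reactants: 24 9,15-diol; 25 angelic acid ((2Z)-2-methylbut-2-enoic acid)
Product: 27 9,15-bis-angelate (C4–OSiEt3; C11–OTBS; C6=CH2), via mixed anhydride 26 (not isolated)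
Conditions: 25 (6 equiv), 2,4,6-Cl3C6H2COCl (6 equiv), Et3N, PhMe, rt; then 24, 80 °C
Reagents that add atoms: none
Why: Yamaguchi-type mixed-anhydride esterification acylates both hindered hydroxyls at the less encumbered angeloyl carbonyl, and omitting DMAP avoids Z→E isomerisation to tiglate.

Step 14
Reactants: 27 9,15-bis-angelate
Product: 30 enone (C4 ketone; C5=C6; C11–OTBS), via C4 alcohol 28 (not isolated), via β,γ-enone 29 (not isolated)
Conditions: IBX (4 equiv), DMSO, 25 °C; aq. NaHCO3 work-up; crude with DBU (0.2 equiv), CH2Cl2, 25 °C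
Reagents that add atoms: none
Why: IBX in DMSO cleaves the triethylsilyl ether selectively in the presence of the TBS ether and oxidises the released secondary alcohol in the same pot, and base then moves the exocyclic β,γ-double bond into conjugation to give the verbenone-type enone, erasing the C4 centre.

Step 15
Reactants: 30 enone (C11–OTBS)
Product: 31 C11 alcohol
Conditions: HF·pyridine, THF–pyridine, 0 °C → rt
Reagents that add atoms: none
Why: Acidic fluoride desilylation removes the hindered TBS ether without the base-induced 1,3-acyl migration of the neighbouring angelates.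

Step 16
Reactants: 31 C11 alcohol
Product: 32 CNP0364726.1 (target)
Conditions: Ac2O, Et3N, DMAP (cat.), CH2Cl2, 0 °C → rt
Reagents that add atoms: acetic anhydride, CC(=O)OC(C)=O
Why: Standard DMAP-catalysed acetylation of the single free secondary hydroxyl completes the target without affecting any stereocentre.

## Compound list

1 | methyl 2-methyl-3-oxobutanoate | COC(=O)C(C)C(C)=O | starting material
2 | methyl 2-methyl-3-(trimethylsilyloxy)but-2-enoate (E/Z mixture) | COC(=O)C(C)=C(C)O[Si](C)(C)C | intermediate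
3 | 1-methoxy-2-methyl-1,3-bis(trimethylsilyloxy)buta-1,3-diene (E/Z mixture) | COC(O[Si](C)(C)C)=C(C)C(=C)O[Si](C)(C)C | intermediate
4 | (2E)-4,4-dimethoxy-2-methylbut-2-enal | O=C/C(C)=C/C(OC)OC | starting material
5 | methyl (5R,6E)-8,8-dimethoxy-2,6-dimethyl-3,5-bis(trimethylsilyloxy)octa-2,6-dienoate | COC(=O)C(C)=C(O[Si](C)(C)C)C[C@@H](O[Si](C)(C)C)/C(C)=C/C(OC)OC | intermediate
6 | methyl (5R,6E)-5-hydroxy-8,8-dimethoxy-2,6-dimethyl-3-oxooct-6-enoate (C2 epimers) | COC(=O)C(C)C(=O)C[C@@H](O)/C(C)=C/C(OC)OC | intermediate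
7 | methyl (3R,5R,6E)-3,5-dihydroxy-8,8-dimethoxy-2,6-dimethyloct-6-enoate (anti diol; C2 epimers) | COC(=O)C(C)[C@H](O)C[C@@H](O)/C(C)=C/C(OC)OC | intermediate
8 | (4R,6R)-6-[(2E)-4,4-dimethoxybut-2-en-2-yl]-4-hydroxy-3-methyloxan-2-one (cis-4,6; C3 epimers) | COC(OC)/C=C(\C)[C@H]1C[C@@H](O)C(C)C(=O)O1 | intermediate
9 | (2E)-3-[(2R,4R)-4-hydroxy-5-methyl-6-oxooxan-2-yl]but-2-enal (C5 epimers) | O=C/C=C(\C)[C@H]1C[C@@H](O)C(C)C(=O)O1 | intermediate
10 | (2E)-3-[(2R,4R)-4-(tert-butyldimethylsilyloxy)-5-methyl-6-oxooxan-2-yl]but-2-enal | O=C/C=C(\C)[C@H]1C[C@@H](O[Si](C)(C)C(C)(C)C)C(C)C(=O)O1 | intermediate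
11 | tert-butyl 3-methylbut-2-enoate | CC(C)=CC(=O)OC(C)(C)C | starting material
12 | tert-butyl[(1-tert-butoxy-3-methylbuta-1,3-dien-1-yl)oxy]dimethylsilane | C=C(C)C=C(OC(C)(C)C)O[Si](C)(C)C(C)(C)C | intermediate
13 | trichlorosilyl ether of 14 (5-OSiCl3) | CC(C)(C)OC(=O)/C=C(\C)C[C@H](O[Si](Cl)(Cl)Cl)/C=C(\C)[C@H]1C[C@@H](O[Si](C)(C)C(C)(C)C)C(C)C(=O)O1 | intermediate
14 | tert-butyl (2E,5S,6E)-5-hydroxy-3-methyl-7-[(2R,4R)-4-(tert-butyldimethylsilyloxy)-5-methyl-6-oxooxan-2-yl]octa-2,6-dienoate | CC(C)(C)OC(=O)/C=C(\C)C[C@H](O)/C=C(\C)[C@H]1C[C@@H](O[Si](C)(C)C(C)(C)C)C(C)C(=O)O1 | intermediate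
15 | triethylsilyl ester of 16 (5-OSiEt3, CO2SiEt3) | CC[Si](CC)(CC)OC(=O)/C=C(\C)C[C@H](O[Si](CC)(CC)CC)/C=C(\C)[C@H]1C[C@@H](O[Si](C)(C)C(C)(C)C)C(C)C(=O)O1 | intermediate
16 | (2E,5S,6E)-3-methyl-5-(triethylsilyloxy)-7-[(2R,4R)-4-(tert-butyldimethylsilyloxy)-5-methyl-6-oxooxan-2-yl]octa-2,6-dienoic acid | OC(=O)/C=C(\C)C[C@H](O[Si](CC)(CC)CC)/C=C(\C)[C@H]1C[C@@H](O[Si](C)(C)C(C)(C)C)C(C)C(=O)O1 | intermediate
17 | acid chloride of 16 | ClC(=O)/C=C(\C)C[C@H](O[Si](CC)(CC)CC)/C=C(\C)[C@H]1C[C@@H](O[Si](C)(C)C(C)(C)C)C(C)C(=O)O1 | intermediate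
18 | vinylketene: (5S,6E)-3-methylidene-5-(triethylsilyloxy)-7-[(2R,4R)-4-(tert-butyldimethylsilyloxy)-5-methyl-6-oxooxan-2-yl]octa-1,6-dien-1-one | O=C=CC(=C)C[C@H](O[Si](CC)(CC)CC)/C=C(\C)[C@H]1C[C@@H](O[Si](C)(C)C(C)(C)C)C(C)C(=O)O1 | intermediate
19 | bicyclo[3.1.1]heptan-6-one lactone (C2 ketone; C4–OSiEt3 on the C2 side; C6=CH2; C8–CH3 syn, lactone anti to the C4–C6 bridge) | O=C2[C@H]3[C@@H](O[Si](CC)(CC)CC)CC(=C)[C@@H]2[C@@]3(C)[C@H]1C[C@@H](O[Si](C)(C)C(C)(C)C)C(C)C(=O)O1 | intermediate
20 | lithium aldolate (C1–C2 closed; C2–OLi) | O=C1O[C@@H]2C[C@@H](O[Si](C)(C)C(C)(C)C)[C@@]1(C)[C@]3([O-])[C@H]4[C@@H](O[Si](CC)(CC)CC)CC(=C)[C@@H]3[C@@]24C.[Li+] | intermediate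
21 | lithium xanthate (C2–OC(=S)SLi) | O=C1O[C@@H]2C[C@@H](O[Si](C)(C)C(C)(C)C)[C@@]1(C)[C@]3(OC(=S)[S-])[C@H]4[C@@H](O[Si](CC)(CC)CC)CC(=C)[C@@H]3[C@@]24C.[Li+] | intermediate
22 | bridged lactone S-methyl xanthate (C2–OC(=S)SCH3) | O=C1O[C@@H]2C[C@@H](O[Si](C)(C)C(C)(C)C)[C@@]1(C)[C@]3(OC(=S)SC)[C@H]4[C@@H](O[Si](CC)(CC)CC)CC(=C)[C@@H]3[C@@]24C | intermediate
23 | bridged lactone with C2–H (C4–OSiEt3; C11–OTBS; C6=CH2) | O=C1O[C@@H]2C[C@@H](O[Si](C)(C)C(C)(C)C)[C@@]1(C)[C@@H]3[C@H]4[C@@H](O[Si](CC)(CC)CC)CC(=C)[C@@H]3[C@@]24C | intermediate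
24 | 9,15-diol (C4–OSiEt3; C11–OTBS; C6=CH2) | OC[C@]1(C)[C@@H]2[C@H]3[C@@H](O[Si](CC)(CC)CC)CC(=C)[C@@H]2[C@@]3(C)[C@H](O)C[C@H]1O[Si](C)(C)C(C)(C)C | intermediate
25 | angelic acid, (2Z)-2-methylbut-2-enoic acid | C/C=C(/C)C(=O)O | starting material
26 | angelic 2,4,6-trichlorobenzoic anhydride | C/C=C(/C)C(=O)OC(=O)c1c(Cl)cc(Cl)cc1Cl | intermediate
27 | 9,15-bis-angelate (C4–OSiEt3; C11–OTBS; C6=CH2) | C/C=C(/C)C(=O)OC[C@]1(C)[C@@H]2[C@H]3[C@@H](O[Si](CC)(CC)CC)CC(=C)[C@@H]2[C@@]3(C)[C@H](OC(=O)/C(C)=C\C)C[C@H]1O[Si](C)(C)C(C)(C)C | intermediate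
28 | C4 alcohol (C4–OH; C11–OTBS; C6=CH2) | C/C=C(/C)C(=O)OC[C@]1(C)[C@@H]2[C@H]3[C@@H](O)CC(=C)[C@@H]2[C@@]3(C)[C@H](OC(=O)/C(C)=C\C)C[C@H]1O[Si](C)(C)C(C)(C)C | intermediate
29 | β,γ-enone (C4 ketone; C6=CH2; C11–OTBS) | C/C=C(/C)C(=O)OC[C@]1(C)[C@@H]2[C@H]3C(=O)CC(=C)[C@@H]2[C@@]3(C)[C@H](OC(=O)/C(C)=C\C)C[C@H]1O[Si](C)(C)C(C)(C)C | intermediate
30 | enone (C4 ketone; C5=C6; C11–OTBS) | C/C=C(/C)C(=O)OC[C@]1(C)[C@@H]2[C@H]3C(=O)C=C(C)[C@@H]2[C@@]3(C)[C@H](OC(=O)/C(C)=C\C)C[C@H]1O[Si](C)(C)C(C)(C)C | intermediate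
31 | C11 alcohol (9,15-bis-angelate enone) | C/C=C(/C)C(=O)OC[C@]1(C)[C@@H]2[C@H]3C(=O)C=C(C)[C@@H]2[C@@]3(C)[C@H](OC(=O)/C(C)=C\C)C[C@H]1O | intermediate
32 | CNP0364726.1, (1S,2S,3R,7R,8R,9R,11R) in the labels above | C/C=C(/C)C(=O)OC[C@]1(C)[C@@H]2[C@H]3C(=O)C=C(C)[C@@H]2[C@@]3(C)[C@H](OC(=O)/C(C)=C\C)C[C@H]1OC(C)=O | target

## Step count and risks

Total step count: 16. Longest linear sequence: 15 (steps 1–5 and 7–16; step 6 is a one-step side branch).

**Step 9 (vinylketene [2+2]).** The alkene carries an allylic C–O bond on each side and may be too poor a nucleophile for the ketene, so that dimerisation wins. The C9 lactone centre also has an inherent facial bias that probably opposes the C4 control. The fallback keeps the same precursor but switches to the more electrophilic keteniminium manifold. It sets out from 16: acid chloride 17 and vinylketene 18 are generated as before, and 18 is intercepted at −20 °C with pyrrolidine to give the β,γ-unsaturated pyrrolidine amide F1. Tf2O and 2,4,6-collidine in 1,2-dichloroethane (0 → 80 °C) convert it into the keteniminium triflate F2. Intramolecular [2+2] with the same alkene, with the same regiochemistry and the same A(1,3) facial control, gives the cyclobutaniminium triflate F3. Aqueous NaHCO3 hydrolysis brings the route back at 19.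

**Step 10 (transannular aldol with in situ xanthylation).** The aldolate is a crowded tertiary alkoxide, 1,3-syn to the C4 silyl ether. It may revert by retro-aldol on warming or resist reaction with CS2. The fallback closes the ring reductively and avoids alkoxide chemistry afterwards. It sets out from 19: the lactone enolate (LiHMDS, −78 °C) is quenched with NBS to give the α-bromo lactone F4. SmI2 (THF, −78 °C) forms a samarium(III) enolate chelated to the cyclobutanone, which adds irreversibly (intramolecular Reformatsky) and gives on protonation the tertiary alcohol F5. Acylation with methyl chlorooxoacetate and DMAP gives the methyl oxalate F6. Bu3SnH/AIBN in toluene at 110 °C then removes the C2 oxygen, and the route is rejoined at 23.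

**Step 13 (double angeloylation).** The neopentyl primary and especially the hindered C9 secondary hydroxyl may acylate sluggishly, and prolonged heating risks isomerisation to tiglate. The fallback builds the angelate double bonds on the ester instead. It sets out from 24, which is acylated (EDC, DMAP, CH2Cl2) with the unhindered 2-[bis(2,2,2-trifluoroethoxy)phosphoryl]propanoic acid to give the bis(phosphonopropionate) F7. A double Still–Gennari olefination with acetaldehyde (KHMDS, 18-crown-6, THF, −78 °C) gives the two (Z)-2-methylbut-2-enoates and returns at 27.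

## Further compounds

F1 | step 9 | β,γ-unsaturated pyrrolidine amide (from vinylketene 18 and pyrrolidine) | O=C(N1CCCC1)CC(=C)C[C@H](O[Si](CC)(CC)CC)/C=C(\C)[C@H]1C[C@@H](O[Si](C)(C)C(C)(C)C)C(C)C(=O)O1
F2 | step 9 | keteniminium triflate | C=C(C=C=[N+]1CCCC1)C[C@H](O[Si](CC)(CC)CC)/C=C(\C)[C@H]2C[C@@H](O[Si](C)(C)C(C)(C)C)C(C)C(=O)O2.[O-]S(=O)(=O)C(F)(F)F
F3 | step 9 | cyclobutaniminium triflate (iminium analogue of 19) | C1CC[N+](C1)=C2[C@H]3[C@@H](O[Si](CC)(CC)CC)CC(=C)[C@@H]2[C@@]3(C)[C@H]4C[C@@H](O[Si](C)(C)C(C)(C)C)C(C)C(=O)O4.[O-]S(=O)(=O)C(F)(F)F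
F4 | step 10 | α-bromo lactone of 19 (C1–Br, epimers) | O=C2[C@H]3[C@@H](O[Si](CC)(CC)CC)CC(=C)[C@@H]2[C@@]3(C)[C@H]1C[C@@H](O[Si](C)(C)C(C)(C)C)C(C)(Br)C(=O)O1
F5 | step 10 | bridged lactone tertiary alcohol (C2–OH) | O=C1O[C@@H]2C[C@@H](O[Si](C)(C)C(C)(C)C)[C@@]1(C)[C@]3(O)[C@H]4[C@@H](O[Si](CC)(CC)CC)CC(=C)[C@@H]3[C@@]24C
F6 | step 10 | bridged lactone methyl oxalate (C2–OC(=O)CO2CH3) | O=C1O[C@@H]2C[C@@H](O[Si](C)(C)C(C)(C)C)[C@@]1(C)[C@]3(OC(=O)C(=O)OC)[C@H]4[C@@H](O[Si](CC)(CC)CC)CC(=C)[C@@H]3[C@@]24C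
F7 | step 13 | 9,15-bis{2-[bis(2,2,2-trifluoroethoxy)phosphoryl]propanoate} of 24 | CC(C(=O)OC[C@]1(C)[C@@H]2[C@H]3[C@@H](O[Si](CC)(CC)CC)CC(=C)[C@@H]2[C@@]3(C)[C@H](OC(=O)C(C)P(=O)(OCC(F)(F)F)OCC(F)(F)F)C[C@H]1O[Si](C)(C)C(C)(C)C)P(=O)(OCC(F)(F)F)OCC(F)(F)F
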